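## Retrosynthetic overview

1. The target is reached last by desilylation, O8-angeloylation and C11 α-methylenation of a 1,10-epoxy-2-ol, which comes from Payne shift of a cis-1,2-oxirane flanked by the tertiary C10 alcohol.
2. Key disconnection: C8–O ⇒ C8–Si ⇒ C8–H. The strategy rests on C8–H being γ to O10 (O10–C10–C9–C8) and on O8 and O10 being cis on the ten-membered ring, so a five-membered oxasilolane (O10–Si–C8–C9–C10) can bridge the carbocycle.
3. The ten-membered carbocycle is closed by ring-closing metathesis at C1=C2 of a lactone diene, followed by O10-directed epoxidation.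
4. The diene comes from Z-selective olefination at C4=C5 of a lactone aldehyde; the C7–C8 bond comes from trans conjugate addition of a linalool-derived C8–C10 Grignard reagent to the silyl ether of (S)-5-(hydroxymethyl)furan-2(5H)-one.
5. Ring order: γ-lactone (chiral pool) → carbocycle → 1,2-oxirane → oxasilolane (key step, opened again by oxidation) → 1,10-oxirane.

Key step: step 16

Assumption: atom numbers C1–C15 are those of the germacranolide skeleton of the target (C1–C10 ring, C11–C13 lactone, C14 on C10, C15 on C4) and are used for acyclic intermediates too; (R)-linalool is taken as enantiomerically pure, and its carbinol carbon becomes C10.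

## Route

Step 1
Reactants: 1 (R)-linalool
Product: 2 (R)-linalool triethylsilyl ether
Conditions: TESOTf, 2,6-lutidine, CH2Cl2, −78 → 0 °C
Reagents that add atoms: triethylsilyl triflate CC[Si](CC)(CC)OS(=O)(=O)C(F)(F)F
Why: O-silylation of the tertiary allylic alcohol with a silyl triflate masks O10 for the radical and organometallic steps and leaves the C10 stereocentre untouched.

Step 2
Reactants: 2 (R)-linalool triethylsilyl ether
Product: 4 (4R)-4-methyl-4-(triethylsilyloxy)hex-5-enoic acid, via aldehyde 3 (not isolated)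
Conditions: O3, CH2Cl2, −78 °C (Sudan Red 7B end point); PPh3; then NaClO2, NaH2PO4, 2-methyl-2-butene, t-BuOH/H2O, 0 °C → rt
Reagents that add atoms: ozone [O-][O+]=O; sodium chlorite [Na+].[O-]Cl=O
Why: Ozonolysis should cleave the electron-rich trisubstituted alkene ahead of the vinyl group, which is deactivated by the allylic oxygen, and Pinnick oxidation of the aldehyde gives the acid whose α-carbon is C8.

Step 3
Reactants: 4 (4R)-4-methyl-4-(triethylsilyloxy)hex-5-enoic acid
Product: 6 triethyl{[(3R)-5-iodo-3-methylpent-1-en-3-yl]oxy}silane, via Barton ester 5 (not isolated)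
Conditions: N-hydroxypyridine-2-thione, DCC, CH2Cl2, 0 °C → rt, dark; then CHI3, hν (tungsten lamp), rt
Reagents that add atoms: iodoform IC(I)I; N-hydroxypyridine-2-thione On1ccccc1=S (held only in 5)
Why: Barton decarboxylative iodination (radical chain through the thiohydroxamate ester with iodine transfer from iodoform) removes the extra carbon and leaves C8 as a primary iodide; the primary radical has no fast cyclisation onto the vinyl group.

Step 4
Reactants: 7 (S)-5-(hydroxymethyl)furan-2(5H)-one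
Product: 8 (S)-5-[(tert-butyldimethylsilyloxy)methyl]furan-2(5H)-one
Conditions: TBSCl, imidazole, CH2Cl2, 0 °C → rt
Reagents that add atoms: tert-butyldimethylsilyl chloride CC(C)(C)[Si](C)(C)Cl
Why: Silylation of the primary alcohol gives the bulky C5 substituent that will shield one face of the butenolide.

Step 5
Reactants: 6 triethyl{[(3R)-5-iodo-3-methylpent-1-en-3-yl]oxy}silane; 8 (S)-5-[(tert-butyldimethylsilyloxy)methyl]furan-2(5H)-one
Product: 11 (4S,5S)-5-[(tert-butyldimethylsilyloxy)methyl]-4-[(3R)-3-methyl-3-(triethylsilyloxy)pent-4-en-1-yl]dihydrofuran-2(3H)-one, via Grignard reagent 9 (not isolated), via silyl ketene acetal 10 (not isolated)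
Conditions: Mg (activated), THF, 0 °C → rt; then CuBr·SMe2 (10 mol %), TMSCl, 8, THF, −78 °C; aq. NH4Cl
Reagents that add atoms: magnesium [Mg] (held only in 9); chlorotrimethylsilane C[Si](C)(C)Cl (held only in 10)
Why: Copper-catalysed, TMSCl-accelerated conjugate addition of the Grignard reagent forms C7–C8; the nucleophile adds anti to the CH2OTBS group on C6, which sets C7 trans to C6.

Step 6
Reactants: 11 conjugate adduct
Product: 12 (4S,5S)-5-(hydroxymethyl)-4-[(3R)-3-hydroxy-3-methylpent-4-en-1-yl]dihydrofuran-2(3H)-one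
Conditions: HF·pyridine, pyridine, THF, 0 °C → rt
Reagents that add atoms: none
Why: Fluoride cleaves both silyl ethers under buffered conditions; the primary alcohol is needed for oxidation and the tertiary C10 alcohol is tolerated in all steps up to the metathesis.

Step 7
Reactants: 12 diol lactone
Product: 13 (2S,3S)-3-[(3R)-3-hydroxy-3-methylpent-4-en-1-yl]-5-oxotetrahydrofuran-2-carbaldehyde
Conditions: Dess–Martin periodinane, NaHCO3, CH2Cl2, 0 °C → rt; used crude
Reagents that add atoms: none
Why: Dess–Martin oxidation converts only the primary alcohol (the tertiary one is inert); buffering and direct use should prevent epimerisation at C6, whose trans arrangement is also the thermodynamic one.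

Step 8
Reactants: 14 methyl bis(2,2,2-trifluoroethyl)phosphonoacetate; 15 allyl bromide
Product: 16 methyl 2-[bis(2,2,2-trifluoroethoxy)phosphoryl]pent-4-enoate (racemic)
Conditions: NaH, THF, 0 °C; then 15, 0 °C → rt (14 in slight excess)
Reagents that add atoms: none
Why: SN2 C-alkylation of the stabilised phosphonate anion installs the allyl group (C3, C2 and the later-lost terminal carbon) on the future C4.

Step 9
Reactants: 13 lactone aldehyde; 16 allylated phosphonate
Product: 17 methyl (2Z)-2-({(2S,3S)-3-[(3R)-3-hydroxy-3-methylpent-4-en-1-yl]-5-oxotetrahydrofuran-2-yl}methylidene)pent-4-enoate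
Conditions: 16, KHMDS, 18-crown-6, THF, −78 °C; then 13, −78 °C
Reagents that add atoms: none
Why: Still–Gennari olefination: the electron-poor trifluoroethyl phosphonate eliminates under kinetic control to the (Z)-enoate, so the ester carbon (C15) is cis to C6 and the allyl carbon C3 is trans to it, as the ring needs.

Step 10
Reactants: 17 (Z)-enoate lactone
Product: 18 (4S,5S)-5-[(1Z)-2-(hydroxymethyl)penta-1,4-dien-1-yl]-4-[(3R)-3-hydroxy-3-methylpent-4-en-1-yl]tetrahydrofuran-2-ol (anomers)
Conditions: DIBAL-H (5 equiv), CH2Cl2, −78 °C; Rochelle salt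
Reagents that add atoms: none
Why: DIBAL reduction takes the conjugated ester to the allylic alcohol while the lactone stops at the lactol (stable aluminium hemiacetal at −78 °C); this avoids an unreliable ester-versus-lactone selection.

Step 11
Reactants: 18 lactol triol
Product: 19 (4S,5S)-5-[(1Z)-2-{[(tert-butyldimethylsilyl)oxy]methyl}penta-1,4-dien-1-yl]-4-[(3R)-3-hydroxy-3-methylpent-4-en-1-yl]tetrahydrofuran-2-ol
Conditions: TBSCl (1.05 equiv), imidazole, CH2Cl2, −20 → 0 °C
Reagents that add atoms: tert-butyldimethylsilyl chloride CC(C)(C)[Si](C)(C)Cl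
Why: The primary allylic hydroxyl is silylated faster than the lactol and tertiary hydroxyls (steric selection).

Step 12
Reactants: 19 silylated lactol
Product: 20 (4S,5S)-5-[(1Z)-2-{[(tert-butyldimethylsilyl)oxy]methyl}penta-1,4-dien-1-yl]-4-[(3R)-3-hydroxy-3-methylpent-4-en-1-yl]dihydrofuran-2(3H)-one
Conditions: TPAP (5 mol %), NMO, 4 Å MS, CH2Cl2, rt
Reagents that add atoms: none
Why: Ley–Griffith oxidation returns the lactol to the lactone; the tertiary alcohol, silyl ether and alkenes are inert.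

Step 13
Reactants: 20 lactone diene
Product: 21 (1Z,4Z,6S,7S,10R)-15-(tert-butyldimethylsilyloxy)-10-hydroxygermacra-1,4-dien-12,6-olide
Conditions: Grubbs II catalyst (10 mol %), 1,4-benzoquinone (20 mol %), toluene (1 mM), 80 °C, argon sparge
Reagents that add atoms: none
Why: Ring-closing metathesis: the carbene should load on the unhindered allyl terminus and close onto the vinyl carbinol (the free allylic hydroxyl assists); the new C1=C2 bond should be Z because an E,E-cyclodeca-1,4-diene is too strained.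

Step 14
Reactants: 21 macrocyclic allylic alcohol
Product: 22 (1S,2S,4Z,6S,7S,10R)-15-(tert-butyldimethylsilyloxy)-1,2-epoxy-10-hydroxygermacr-4-en-12,6-olide
Conditions: VO(acac)2 (10 mol %), t-BuOOH (decane), CH2Cl2, 0 °C → rt
Reagents that add atoms: tert-butyl hydroperoxide CC(C)(C)OO
Why: Vanadium-catalysed hydroxyl-directed epoxidation: the vanadate ester of O10 should deliver oxygen to the C1=C2 face syn to O10, as it does for medium-ring cis-cycloalkenols, setting C1 and C2; C4=C5 has no free hydroxyl and should stay.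

Step 15
Reactants: 22 cis-epoxy alcohol
Product: 23 (1S,2S,4Z,6S,7S,10R)-15-(tert-butyldimethylsilyloxy)-10-(diethylsilyloxy)-1,2-epoxygermacr-4-en-12,6-olide
Conditions: Et2SiHCl, Et3N, DMAP (cat.), CH2Cl2, 0 °C → rt; filtered through Florisil and used directly
Reagents that add atoms: chlorodiethylsilane CC[SiH](Cl)CC
Why: O-silylation of the tertiary alcohol with the small chlorohydrosilane attaches the Si–H tether to O10; the amine base is too weak to trigger epoxide migration.

Step 16
Reactants: 23 O10 diethyl(hydrido)silyl ether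
Product: 24 (1S,2S,4Z,6R,7S,8S,10R)-15-(tert-butyldimethylsilyloxy)-1,2-epoxy-8,10-(diethylsilanediyloxy)germacr-4-en-12,6-olide (SiEt2 bonded to C8 and to O10)
Conditions: [Ir(cod)OMe]2 (2.5 mol %), 3,4,7,8-tetramethyl-1,10-phenanthroline (6 mol %), norbornene (1.5 equiv), THF, 100 °C, sealed tube
Reagents that add atoms: none
Why: Proposed new method: oxidative addition of the Si–H bond of 23 to the iridium(I)–phenanthroline catalyst, cleavage of the C8–H bond on the O10 face through a six-membered iridacycle (Ir–Si–O10–C10–C9–C8) and C–Si reductive elimination should give the oxasilolane, with norbornene taking up the hydrogen; the closest known reaction type is the iridium-catalysed, hydroxyl-directed γ-C–H silylation of (hydrido)silyl ethers of simple alcohols that is followed by oxidation to 1,3-diols, which has not been shown for a ring methylene of a ten-membered epoxy lactone. The five-membered ring (O10–Si–C8–C9–C10) closes at the C8–Si bond as a two-atom bridge over C8–C9–C10 of the carbocycle. The new stereocentre C8 is set by the tether, since only the C8 hydrogen cis to O10 can be bridged, so silicon ends up 8,10-syn (8S). The step needs γ-selectivity for C8: the C14 hydrogens are β (four-membered ring), C7–H is δ, and the other γ hydrogen (C2–H) is trans to C10 on the cis-oxirane, so a ring through it would be a trans-fused bicyclo[3.1.0] system. Chemoselectivity over C4=C5 should come from its trisubstitution, its two allylic oxygens and the presence of norbornene as the better hydrogen acceptor.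

Step 17
Reactants: 24 oxasilolane
Product: 25 (1S,2S,4Z,6R,7R,8S,10R)-15-(tert-butyldimethylsilyloxy)-1,2-epoxy-8,10-dihydroxygermacr-4-en-12,6-olide
Conditions: H2O2 (30 % aq.), KF, KHCO3, THF/MeOH, rt → 40 °C
Reagents that add atoms: hydrogen peroxide OO
Why: Tamao–Fleming oxidation: hydroperoxide adds to the activated alkoxysilane and C8 migrates from silicon to oxygen with retention, giving the 8,10-syn diol; bicarbonate is too weak a base for epoxide migration or lactone exchange.

Step 18
Reactants: 25 8,10-diol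
Product: 26 (1S,2S,4Z,6R,7R,8S,10R)-15-(tert-butyldimethylsilyloxy)-1,2-epoxy-10-hydroxy-8-(4-methoxybenzyloxy)germacr-4-en-12,6-olide
Conditions: 2-(4-methoxybenzyloxy)-4-methylquinoline, MeOTf, MgO, PhCF3, 0 °C → rt
Reagents that add atoms: 2-(4-methoxybenzyloxy)-4-methylquinoline COc1ccc(COc2cc(C)c3ccccc3n2)cc1
Why: Near-neutral benzyl transfer from the N-methylated 2-alkoxyquinolinium salt etherifies the secondary C8 hydroxyl and not the tertiary one; an ether is chosen because a silyl group on O8 would migrate to the syn O10 alkoxide in step 19, and a free O8 would attack the lactone.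

Step 19
Reactants: 26 8-O-PMB epoxy alcohol
Product: 28 (1R,2S,4Z,6R,7R,8S,10R)-15-(tert-butyldimethylsilyloxy)-1,10-epoxy-8-(4-methoxybenzyloxy)-2-(triethylsilyloxy)germacr-4-en-12,6-olide, via sodium alkoxide 27 (not isolated)
Conditions: NaH, THF, 0 °C → rt; then TESCl, 0 °C
Reagents that add atoms: chlorotriethylsilane CC[Si](Cl)(CC)CC; sodium hydride [Na+].[H-] (sodium held only in 27)
Why: Payne rearrangement: the O10 alkoxide opens the oxirane at C1 from the back (3-exo-tet, inversion at C1, C2 and C10 untouched) to give the trans-1,10-epoxide and the C2 alkoxide, favoured as the more substituted epoxide and less hindered alkoxide and taken out of the equilibrium by silylation.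

Step 20
Reactants: 28 1,10-epoxide lactone
Product: 31 (1R,2S,4Z,6R,7R,8S,10R)-15-(tert-butyldimethylsilyloxy)-1,10-epoxy-8-(4-methoxybenzyloxy)-2-(triethylsilyloxy)germacra-4,11(13)-dien-12,6-olide, via Mannich base 29 (not isolated), via ammonium iodide 30 (not isolated)
Conditions: LiHMDS, THF, −78 °C; Eschenmoser's salt, −78 → 0 °C; MeI, MeOH, rt; NaHCO3 (aq)/CH2Cl2
Reagents that add atoms: Eschenmoser's salt C=[N+](C)C.[I-]; iodomethane CI (held only in 30)
Why: α-Methylenation by Mannich reaction of the lactone lithium enolate, N-methylation and elimination of trimethylamine; it is done before the C8 ester is present, because a C11 enolate would otherwise attack that ester.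

Step 21
Reactants: 31 α-methylene lactone
Product: 32 (1R,2S,4Z,6R,7R,8S,10R)-15-(tert-butyldimethylsilyloxy)-1,10-epoxy-8-hydroxy-2-(triethylsilyloxy)germacra-4,11(13)-dien-12,6-olide
Conditions: DDQ, CH2Cl2/pH 7 phosphate buffer, 0 °C
Reagents that add atoms: none
Why: Oxidative cleavage of the 4-methoxybenzyl ether by DDQ (benzylic oxidation to the oxocarbenium ion, then hydrolysis) frees only O8; silyl ethers, epoxide and methylene lactone tolerate the buffered conditions.

Step 22
Reactants: 32 C8 alcohol; 33 angelic acid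
Product: 35 (1R,2S,4Z,6R,7R,8S,10R)-8-angeloyloxy-15-(tert-butyldimethylsilyloxy)-1,10-epoxy-2-(triethylsilyloxy)germacra-4,11(13)-dien-12,6-olide, via mixed anhydride 34 (not isolated)
Conditions: 33, 2,4,6-trichlorobenzoyl chloride, Et3N, toluene, rt; then 32, toluene, 80 °C (no DMAP)
Reagents that add atoms: 2,4,6-trichlorobenzoyl chloride O=C(Cl)c1c(Cl)cc(Cl)cc1Cl (held only in 34)
Why: Yamaguchi-type esterification through the mixed anhydride; leaving out the nucleophilic catalyst avoids addition–elimination at the enoate and so should keep the Z (angelate) geometry.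

Step 23
Reactants: 35 bis-silyl ether
Product: 36 EANPDB:COMP_00180, (1R,2S,4Z,6R,7R,8S,10R)-8-angeloyloxy-1,10-epoxy-2,15-dihydroxygermacra-4,11(13)-dien-12,6-olide
Conditions: Et3N·3HF, MeCN, rt
Reagents that add atoms: none
Why: Fluoride desilylation under nearly neutral conditions removes the secondary TES and primary TBS groups without acid-induced transannular opening of the 1,10-epoxide or base-induced addition to the methylene lactone.

## Compound list

1 | (R)-linalool | C=C[C@](C)(O)CCC=C(C)C | starting material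
2 | (R)-linalool triethylsilyl ether | C=C[C@](C)(O[Si](CC)(CC)CC)CCC=C(C)C | intermediate
3 | (4R)-4-methyl-4-(triethylsilyloxy)hex-5-enal | C=C[C@](C)(O[Si](CC)(CC)CC)CCC=O | intermediate (not isolated)
4 | (4R)-4-methyl-4-(triethylsilyloxy)hex-5-enoic acid | C=C[C@](C)(O[Si](CC)(CC)CC)CCC(=O)O | intermediate
5 | 2-thioxopyridin-1(2H)-yl ester of 4 (Barton ester) | C=C[C@](C)(O[Si](CC)(CC)CC)CCC(=O)On1ccccc1=S | intermediate (not isolated)
6 | triethyl{[(3R)-5-iodo-3-methylpent-1-en-3-yl]oxy}silane (C8 iodide) | C=C[C@](C)(O[Si](CC)(CC)CC)CCI | intermediate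
7 | (S)-5-(hydroxymethyl)furan-2(5H)-one | O=C1C=C[C@@H](CO)O1 | starting material
8 | (S)-5-[(tert-butyldimethylsilyloxy)methyl]furan-2(5H)-one | O=C1C=C[C@@H](CO[Si](C)(C)C(C)(C)C)O1 | intermediate
9 | [(3R)-3-methyl-3-(triethylsilyloxy)pent-4-en-1-yl]magnesium iodide | C=C[C@](C)(O[Si](CC)(CC)CC)CC[Mg]I | intermediate (not isolated)
10 | trimethylsilyl ketene acetal of 11 | C[Si](C)(C)OC1=C[C@H](CC[C@@](C)(O[Si](CC)(CC)CC)C=C)[C@@H](CO[Si](C)(C)C(C)(C)C)O1 | intermediate (not isolated)
11 | (4S,5S)-5-[(tert-butyldimethylsilyloxy)methyl]-4-[(3R)-3-methyl-3-(triethylsilyloxy)pent-4-en-1-yl]dihydrofuran-2(3H)-one | O=C1C[C@H](CC[C@@](C)(O[Si](CC)(CC)CC)C=C)[C@@H](CO[Si](C)(C)C(C)(C)C)O1 | intermediate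
12 | (4S,5S)-5-(hydroxymethyl)-4-[(3R)-3-hydroxy-3-methylpent-4-en-1-yl]dihydrofuran-2(3H)-one | O=C1C[C@H](CC[C@@](C)(O)C=C)[C@@H](CO)O1 | intermediate
13 | (2S,3S)-3-[(3R)-3-hydroxy-3-methylpent-4-en-1-yl]-5-oxotetrahydrofuran-2-carbaldehyde | O=C1C[C@H](CC[C@@](C)(O)C=C)[C@@H](C=O)O1 | intermediate
14 | methyl bis(2,2,2-trifluoroethyl)phosphonoacetate | COC(=O)CP(=O)(OCC(F)(F)F)OCC(F)(F)F | starting material
15 | allyl bromide | C=CCBr | starting material
16 | methyl 2-[bis(2,2,2-trifluoroethoxy)phosphoryl]pent-4-enoate (racemic) | COC(=O)C(CC=C)P(=O)(OCC(F)(F)F)OCC(F)(F)F | intermediate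
17 | (Z)-enoate: lactone with C6–CH=C(CO2Me)(allyl), ester cis to C6 | O=C1C[C@H](CC[C@@](C)(O)C=C)[C@@H](/C=C(\C(=O)OC)CC=C)O1 | intermediate
18 | lactol triol (C12 lactol, C15–OH, C10–OH; anomers) | OC1C[C@H](CC[C@@](C)(O)C=C)[C@@H](/C=C(\CO)CC=C)O1 | intermediate
19 | 15-O-TBS lactol | OC1C[C@H](CC[C@@](C)(O)C=C)[C@@H](/C=C(\CO[Si](C)(C)C(C)(C)C)CC=C)O1 | intermediate
20 | lactone diene: (4S,5S)-lactone with C6–CH=C(CH2OTBS)(allyl) and C7–CH2CH2C(CH3)(OH)CH=CH2 | O=C1C[C@H](CC[C@@](C)(O)C=C)[C@@H](/C=C(\CO[Si](C)(C)C(C)(C)C)CC=C)O1 | intermediate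
21 | (1Z,4Z,6S,7S,10R)-15-(TBS-oxy)-10-hydroxygermacra-1,4-dien-12,6-olide (ten-membered ring, trans-fused lactone, C3 and C6 trans across C4=C5) | C1C(=O)O[C@@H]2/C=C(\CO[Si](C)(C)C(C)(C)C)C/C=C\[C@](C)(O)CC[C@@H]12 | intermediate
22 | (1S,2S,4Z,6S,7S,10R)-15-(TBS-oxy)-1,2-epoxy-10-hydroxygermacr-4-en-12,6-olide (cis-oxirane syn to 10-OH) | C1C(=O)O[C@@H]2/C=C(\CO[Si](C)(C)C(C)(C)C)C[C@@H]3O[C@@H]3[C@](C)(O)CC[C@@H]12 | intermediate
23 | 10-O-diethyl(hydrido)silyl ether of 22 (key-step precursor) | C1C(=O)O[C@@H]2/C=C(\CO[Si](C)(C)C(C)(C)C)C[C@@H]3O[C@@H]3[C@](C)(O[SiH](CC)CC)CC[C@@H]12 | intermediate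
24 | oxasilolane: SiEt2 bridging C8 (C–Si, 8S) and O10 (key-step product) | C1C(=O)O[C@@H]2/C=C(\CO[Si](C)(C)C(C)(C)C)C[C@@H]3O[C@@H]3[C@@]4(C)C[C@H]([Si](CC)(CC)O4)[C@@H]12 | intermediate
25 | (1S,2S,4Z,6R,7R,8S,10R)-15-(TBS-oxy)-1,2-epoxy-8,10-dihydroxygermacr-4-en-12,6-olide | C1C(=O)O[C@@H]2/C=C(\CO[Si](C)(C)C(C)(C)C)C[C@@H]3O[C@@H]3[C@](C)(O)C[C@H](O)[C@@H]12 | intermediate
26 | 8-O-(4-methoxybenzyl) ether of 25 | C1C(=O)O[C@@H]2/C=C(\CO[Si](C)(C)C(C)(C)C)C[C@@H]3O[C@@H]3[C@](C)(O)C[C@H](OCc4ccc(OC)cc4)[C@@H]12 | intermediate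
27 | sodium 2-alkoxide of the rearranged (1R,10R)-1,10-epoxide | C1C(=O)O[C@@H]2/C=C(\CO[Si](C)(C)C(C)(C)C)C[C@H]([O-])[C@H]3O[C@]3(C)C[C@H](OCc4ccc(OC)cc4)[C@@H]12.[Na+] | intermediate (not isolated)
28 | (1R,2S,4Z,6R,7R,8S,10R)-15-(TBS-oxy)-1,10-epoxy-8-(PMB-oxy)-2-(TES-oxy)germacr-4-en-12,6-olide | C1C(=O)O[C@@H]2/C=C(\CO[Si](C)(C)C(C)(C)C)C[C@H](O[Si](CC)(CC)CC)[C@H]3O[C@]3(C)C[C@H](OCc4ccc(OC)cc4)[C@@H]12 | intermediate
29 | 11-[(dimethylamino)methyl] lactone (Mannich base, C11 epimers) | CN(C)CC1C(=O)O[C@@H]2/C=C(\CO[Si](C)(C)C(C)(C)C)C[C@H](O[Si](CC)(CC)CC)[C@H]3O[C@]3(C)C[C@H](OCc4ccc(OC)cc4)[C@@H]12 | intermediate (not isolated)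
30 | 11-[(trimethylammonio)methyl] lactone iodide | C[N+](C)(C)CC1C(=O)O[C@@H]2/C=C(\CO[Si](C)(C)C(C)(C)C)C[C@H](O[Si](CC)(CC)CC)[C@H]3O[C@]3(C)C[C@H](OCc4ccc(OC)cc4)[C@@H]12.[I-] | intermediate (not isolated)
31 | 11(13)-methylene lactone with 8-OPMB, 2-OTES, 15-OTBS | C=C1C(=O)O[C@@H]2/C=C(\CO[Si](C)(C)C(C)(C)C)C[C@H](O[Si](CC)(CC)CC)[C@H]3O[C@]3(C)C[C@H](OCc4ccc(OC)cc4)[C@@H]12 | intermediate
32 | 8-hydroxy methylene lactone with 2-OTES, 15-OTBS | C=C1C(=O)O[C@@H]2/C=C(\CO[Si](C)(C)C(C)(C)C)C[C@H](O[Si](CC)(CC)CC)[C@H]3O[C@]3(C)C[C@H](O)[C@@H]12 | intermediate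
33 | angelic acid, (Z)-2-methylbut-2-enoic acid | C/C=C(/C)C(=O)O | starting material
34 | angelic 2,4,6-trichlorobenzoic anhydride | C/C=C(/C)C(=O)OC(=O)c1c(Cl)cc(Cl)cc1Cl | intermediate (not isolated)
35 | 8-O-angelate with 2-OTES, 15-OTBS | C=C1C(=O)O[C@@H]2/C=C(\CO[Si](C)(C)C(C)(C)C)C[C@H](O[Si](CC)(CC)CC)[C@H]3O[C@]3(C)C[C@H](OC(=O)/C(C)=C\C)[C@@H]12 | intermediate
36 | EANPDB:COMP_00180, (1R,2S,4Z,6R,7R,8S,10R)-8-angeloyloxy-1,10-epoxy-2,15-dihydroxygermacra-4,11(13)-dien-12,6-olide | C=C1C(=O)O[C@@H]2/C=C(\CO)C[C@H](O)[C@H]3O[C@]3(C)C[C@H](OC(=O)/C(C)=C\C)[C@@H]12 | target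

## Step count and risks

Total step count: 23. Longest linear sequence: 21 steps (from 1 through steps 1–3, 5–7 and 9–23).

Steps most likely to fail:

1. Step 16 (proposed new method). The ring conformer may not bring the C8 hydrogen to the iridium-bound silicon, so that no C–H cleavage occurs. The catalyst may instead hydrosilylate or hydrogenate the C4=C5 bond. The Lewis-acidic iridium silyl species may open the oxirane.
Fallback (known chemistry; the C8 oxygen is brought in at the fragment stage, with C8 set by reagent control instead of by the tether). It sets out from iodide 6 and butenolide 8 and comes back at 26. Kornblum displacement of 6 (NaNO2, phloroglucinol, DMF) gives nitroalkane F1. Its nitronate (DBU cat., MeCN, 0 °C) adds to 8 trans to the C6 substituent and gives nitro lactone F2 (11 with NO2 on C8, C8 epimers). A buffered TiCl3 Nef reaction gives 8-ketone F3. (R)-Me-CBS with catecholborane should reduce it to (8S)-alcohol F4, with the C7-branched side as the large group. Benzyl transfer as in step 18 gives PMB ether F5. F5 is then taken through the operations of steps 6, 7, 9, 10, 11, 12 and 13 to diol F6, aldehyde F7, Z-enoate F8, lactol F9, silyl ether F10, lactone diene F11 and macrocycle F12. The directed epoxidation of step 14 on F12 gives 26.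

2. Step 13. The hindered vinyl carbinol may engage slowly, so that the allyl termini oligomerise. A carbene formed at C1 may attack the trisubstituted C4=C5 bond and contract the ring. Strain in the lactone-fused Z,E-1,4-diene may reverse the closure.
Fallback (the order of ring closure and reduction is changed, so that the metathesis substrate carries a conjugated, metathesis-inert C4=C5 bond). It sets out from enoate 17 and comes back at 21. Ring-closing metathesis of 17 (Grubbs II, Ti(OiPr)4 to keep the ester off ruthenium, toluene, 1 mM) gives macrocyclic enoate F13. DIBAL-H at −78 °C gives macrocyclic lactol diol F14. TBSCl/imidazole gives silyl ether F15, and TPAP/NMO oxidation of the lactol gives 21. This fallback is still a metathesis at C1=C2; it answers ring contraction at C4=C5 but not strain or slow engagement of the vinyl carbinol.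

3. Step 19. The O10 or O2 alkoxide may attack the lactone carbonyl (acyl transfer within or between molecules). The 3-exo opening may be too slow if the ring cannot place O10 anti to the C1–O bond, leaving the equilibrium on the side of the 1,2-epoxide.
Fallback (the epoxide shift is run under aqueous, equilibrating conditions on the ring-opened carboxylate, which has no electrophilic lactone, and the lactone is closed again afterwards). It sets out from 26 and comes back at 28. NaOH (0.5 M) in t-BuOH/H2O at 40 °C saponifies the lactone and shifts the oxirane; careful acidification to pH 5 gives hydroxy acid F16. Because O8 is an ether, only O6 can close the lactone (EDC·HCl, DMAP cat., CH2Cl2), giving hydroxy lactone F17. TESCl/imidazole silylates the C2 hydroxyl and gives 28.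

Further compounds
F1 | step 16 | triethyl{[(3R)-3-methyl-5-nitropent-1-en-3-yl]oxy}silane | C=C[C@](C)(O[Si](CC)(CC)CC)CC[N+](=O)[O-]
F2 | step 16 | nitro lactone: 11 with NO2 on C8 (C8 epimers) | O=C1C[C@H](C(C[C@@](C)(O[Si](CC)(CC)CC)C=C)[N+](=O)[O-])[C@@H](CO[Si](C)(C)C(C)(C)C)O1
F3 | step 16 | 8-oxo analogue of 11 | O=C1C[C@H](C(=O)C[C@@](C)(O[Si](CC)(CC)CC)C=C)[C@@H](CO[Si](C)(C)C(C)(C)C)O1
F4 | step 16 | (8S)-8-hydroxy analogue of 11 | O=C1C[C@H]([C@@H](O)C[C@@](C)(O[Si](CC)(CC)CC)C=C)[C@@H](CO[Si](C)(C)C(C)(C)C)O1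
F5 | step 16 | (8S)-8-(4-methoxybenzyloxy) analogue of 11 | O=C1C[C@H]([C@@H](OCc2ccc(OC)cc2)C[C@@](C)(O[Si](CC)(CC)CC)C=C)[C@@H](CO[Si](C)(C)C(C)(C)C)O1
F6 | step 16 | 8-OPMB analogue of diol 12 | O=C1C[C@H]([C@@H](OCc2ccc(OC)cc2)C[C@@](C)(O)C=C)[C@@H](CO)O1
F7 | step 16 | 8-OPMB analogue of aldehyde 13 | O=C1C[C@H]([C@@H](OCc2ccc(OC)cc2)C[C@@](C)(O)C=C)[C@@H](C=O)O1
F8 | step 16 | 8-OPMB analogue of (Z)-enoate 17 | O=C1C[C@H]([C@@H](OCc2ccc(OC)cc2)C[C@@](C)(O)C=C)[C@@H](/C=C(\C(=O)OC)CC=C)O1
F9 | step 16 | 8-OPMB analogue of lactol 18 | OC1C[C@H]([C@@H](OCc2ccc(OC)cc2)C[C@@](C)(O)C=C)[C@@H](/C=C(\CO)CC=C)O1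
F10 | step 16 | 8-OPMB analogue of silyl ether 19 | OC1C[C@H]([C@@H](OCc2ccc(OC)cc2)C[C@@](C)(O)C=C)[C@@H](/C=C(\CO[Si](C)(C)C(C)(C)C)CC=C)O1
F11 | step 16 | 8-OPMB analogue of lactone diene 20 | O=C1C[C@H]([C@@H](OCc2ccc(OC)cc2)C[C@@](C)(O)C=C)[C@@H](/C=C(\CO[Si](C)(C)C(C)(C)C)CC=C)O1
F12 | step 16 | 8-OPMB analogue of macrocycle 21 | C1C(=O)O[C@@H]2/C=C(\CO[Si](C)(C)C(C)(C)C)C/C=C\[C@](C)(O)C[C@H](OCc3ccc(OC)cc3)[C@@H]12
F13 | step 13 | macrocyclic enoate: 21 with CO2Me in place of CH2OTBS on C4 | C1C(=O)O[C@@H]2/C=C(\C(=O)OC)C/C=C\[C@](C)(O)CC[C@@H]12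
F14 | step 13 | macrocyclic lactol diol (C12 lactol, C15–OH, C10–OH) | C1C(O)O[C@@H]2/C=C(\CO)C/C=C\[C@](C)(O)CC[C@@H]12
F15 | step 13 | 15-O-TBS macrocyclic lactol | C1C(O)O[C@@H]2/C=C(\CO[Si](C)(C)C(C)(C)C)C/C=C\[C@](C)(O)CC[C@@H]12
F16 | step 19 | seco hydroxy acid: 1,10-epoxide with 2-OH, 6-OH, 8-OPMB, 15-OTBS and free C12 acid | OC(=O)C[C@H]1[C@H](O)/C=C(\CO[Si](C)(C)C(C)(C)C)C[C@H](O)[C@H]2O[C@]2(C)C[C@@H]1OCc1ccc(OC)cc1
F17 | step 19 | 2-hydroxy-1,10-epoxy lactone (28 without the TES group) | C1C(=O)O[C@@H]2/C=C(\CO[Si](C)(C)C(C)(C)C)C[C@H](O)[C@H]3O[C@]3(C)C[C@H](OCc4ccc(OC)cc4)[C@@H]12
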